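**Retrosynthetic overview**

1. Feature: the benzo ring of the isocoumarin (C4a, C5 with the ring-A benzyl group, C6–OH, C7–H, C8–OMe, C8a) is a resorcinol ring fused to a 6-methyl-2-pyranone. The localized pyranone C3=C4 bond (C8a=C4a of the target) can serve as the terminal alkene of a dienylketene.
2. Key disconnection: C5–C6, C7–C8 and C8–C8a, leading back to the ketene of acid chloride 16 and (triisopropylsilyloxy)ethyne 21. The ketene oxygen becomes the free 8-OH and the alkyne oxygen the 6-silyl ether.
3. Acid chloride 16 comes from ester 14, made by Pd-catalysed coupling of the zinc enolate of ring-A propanoate 9 with 4-bromo-6-methyl-2-pyranone 11. Ester 9 comes from aldehyde 6 by olefination and conjugate reduction; 6 comes from 3,5-bis(benzyloxy)benzyl alcohol 1 by formylation and a chelation-controlled benzyl-to-methyl exchange.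
4. Ring order: ring A and the pyranone ring are bought; the benzo ring is formed in step 12. End game: 8-O-methylation, desilylation, debenzylation.

Key step: step 12

Assumption: (triisopropylsilyloxy)ethyne 21 is taken to be accessible from monolithium acetylide by the acetylide oxidation and O-silylation sequence that serves for substituted 1-alkynes; the target is achiral, so 14, 15, 16, 23 and 25 are carried as racemates.

**Route**

Step 1
Reactants: 1 3,5-bis(benzyloxy)benzyl alcohol
Product: 2 1,3-bis(benzyloxy)-5-(methoxymethyl)benzene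
Conditions: NaH, MeI, THF, 0 °C to rt
Reagents that add atoms: methyl iodide, CI
Why: Williamson etherification of the only free hydroxyl, a primary benzylic alcohol, should proceed cleanly.

Step 2
Reactants: 2 1,3-bis(benzyloxy)-5-(methoxymethyl)benzene
Product: 4 2,4-bis(benzyloxy)-6-(methoxymethyl)benzaldehyde, via iminium chloride 3 (not isolated)
Conditions: POCl3, DMF, 0 to 70 °C; then H2O
Reagents that add atoms: N,N-dimethylformamide, CN(C)C=O; water, O
Why: Vilsmeier–Haack formylation of the dialkoxyarene should occur at the position ortho to the methoxymethyl group (ortho and para to the two ether oxygens) and not at the more hindered carbon between the two benzyloxy groups, as with orcinol dialkyl ethers.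

Step 3
Reactants: 4 2,4-bis(benzyloxy)-6-(methoxymethyl)benzaldehyde
Product: 5 4-(benzyloxy)-2-hydroxy-6-(methoxymethyl)benzaldehyde
Conditions: MgBr2·OEt2, toluene–Et2O, 80 °C; then 1 M HCl
Reagents that add atoms: none
Why: Chelation-controlled ether cleavage, in which magnesium bound between the aldehyde oxygen and the ortho ether oxygen activates only the ortho benzyl group for removal by bromide, should leave the para benzyl ether and the benzylic methyl ether intact.

Step 4
Reactants: 5 4-(benzyloxy)-2-hydroxy-6-(methoxymethyl)benzaldehyde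
Product: 6 4-(benzyloxy)-2-methoxy-6-(methoxymethyl)benzaldehyde
Conditions: MeI, K2CO3, DMF, 40 °C
Reagents that add atoms: methyl iodide, CI
Why: Williamson O-methylation of the chelated phenol with carbonate in a polar aprotic solvent is standard for ortho-hydroxybenzaldehydes.

Step 5
Reactants: 6 4-(benzyloxy)-2-methoxy-6-(methoxymethyl)benzaldehyde; 7 tert-butyl 2-(diethoxyphosphoryl)acetate
Product: 8 tert-butyl (E)-3-[4-(benzyloxy)-2-methoxy-6-(methoxymethyl)phenyl]prop-2-enoate
Conditions: NaH, THF, 0 °C to rt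
Reagents that add atoms: none
Why: Horner–Wadsworth–Emmons olefination with a stabilized phosphonate should give the E-cinnamate even from a di-ortho-substituted benzaldehyde, and it avoids an unstable electron-rich benzyl halide.

Step 6
Reactants: 8 tert-butyl (E)-3-[4-(benzyloxy)-2-methoxy-6-(methoxymethyl)phenyl]prop-2-enoate
Product: 9 tert-butyl 3-[4-(benzyloxy)-2-methoxy-6-(methoxymethyl)phenyl]propanoate
Conditions: NaBH4, NiCl2·6H2O (cat.), MeOH–THF, 0 °C
Reagents that add atoms: none
Why: Nickel boride conjugate reduction saturates the enoate double bond and should leave the aryl benzyl ether, the benzylic methyl ether and the tert-butyl ester untouched.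

Step 7
Reactants: 10 4-hydroxy-6-methyl-2H-pyran-2-one
Product: 11 4-bromo-6-methyl-2H-pyran-2-one
Conditions: Bu4NBr, P2O5, toluene, 100 °C
Reagents that add atoms: tetrabutylammonium bromide, CCCC[N+](CCCC)(CCCC)CCCC.[Br-]
Why: Dehydroxy-bromination of the vinylogous acid by phosphorylation of the 4-hydroxyl followed by addition–elimination of bromide is an established route to 4-bromo-2-pyranones.

Step 8
Reactants: 9 tert-butyl 3-[4-(benzyloxy)-2-methoxy-6-(methoxymethyl)phenyl]propanoate; 11 4-bromo-6-methyl-2H-pyran-2-one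
Product: 14 tert-butyl 3-[4-(benzyloxy)-2-methoxy-6-(methoxymethyl)phenyl]-2-(6-methyl-2-oxo-2H-pyran-4-yl)propanoate (racemic), via lithium enolate 12 (not isolated), via zinc enolate 13 (not isolated)
Conditions: LiN(i-Pr)2, THF, –78 °C; ZnCl2, –78 °C to rt; then 11, Pd(dba)2 (cat.), P(t-Bu)3 (cat.), THF, rt
Reagents that add atoms: none
Why: Palladium-catalysed α-arylation of a zinc ester enolate (Reformatsky-type Negishi coupling) should join the two halves, because the weakly basic zinc enolate tolerates the base-sensitive pyranone, the vinylogous acyl bromide adds readily to zerovalent palladium and the bulky phosphine favours reductive elimination over β-hydride elimination; the new α-stereocentre is formed racemic and is lost in step 12.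

Step 9
Reactants: 14 tert-butyl 3-[4-(benzyloxy)-2-methoxy-6-(methoxymethyl)phenyl]-2-(6-methyl-2-oxo-2H-pyran-4-yl)propanoate (racemic)
Product: 15 3-[4-(benzyloxy)-2-methoxy-6-(methoxymethyl)phenyl]-2-(6-methyl-2-oxo-2H-pyran-4-yl)propanoic acid (racemic)
Conditions: TFA, Et3SiH, CH2Cl2, 0 °C to rt
Reagents that add atoms: none
Why: Acidolysis of the tert-butyl ester through the tert-butyl cation, which the silane traps before it can alkylate ring A, should spare the pyranone, the aryl benzyl ether and the non-activated benzylic methyl ether.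

Step 10
Reactants: 15 3-[4-(benzyloxy)-2-methoxy-6-(methoxymethyl)phenyl]-2-(6-methyl-2-oxo-2H-pyran-4-yl)propanoic acid (racemic)
Product: 16 3-[4-(benzyloxy)-2-methoxy-6-(methoxymethyl)phenyl]-2-(6-methyl-2-oxo-2H-pyran-4-yl)propanoyl chloride (racemic)
Conditions: (COCl)2, DMF (cat.), CH2Cl2, 0 °C to rt; used crude
Reagents that add atoms: oxalyl chloride, O=C(Cl)C(=O)Cl
Why: Acid chloride formation through the Vilsmeier-type chloroiminium activator is mild, and both ring-A positions ortho to the tether are substituted, so no Friedel–Crafts ring closure can compete.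

Step 11
Reactants: 17 acetylene; 18 triisopropylsilyl trifluoromethanesulfonate
Product: 21 (triisopropylsilyloxy)ethyne, via lithium acetylide 19 (not isolated), via lithium ethynolate 20 (not isolated)
Conditions: n-BuLi, THF, –78 °C; t-BuOOLi (from t-BuOOH and LiN(SiMe3)2), –78 to –20 °C; then 18, –78 °C to rt
Reagents that add atoms: tert-butyl hydroperoxide, CC(C)(C)OO
Why: Electrophilic oxygen transfer from lithium tert-butyl peroxide to a lithium acetylide gives the ynolate, and the hard, bulky silyl triflate should silylate it on oxygen, as in the known preparation of 1-siloxy-1-alkynes.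

Step 12
Reactants: 16 3-[4-(benzyloxy)-2-methoxy-6-(methoxymethyl)phenyl]-2-(6-methyl-2-oxo-2H-pyran-4-yl)propanoyl chloride (racemic); 21 (triisopropylsilyloxy)ethyne
Product: 26 5-{[4-(benzyloxy)-2-methoxy-6-(methoxymethyl)phenyl]methyl}-8-hydroxy-3-methyl-6-(triisopropylsilyloxy)-1H-isochromen-1-one, via ketene 22 (not isolated), via cyclobutenone 23 (not isolated), via dienylketene 24 (not isolated), via cyclohexadienone 25 (not isolated)
Conditions: Et3N, toluene, 0 °C to rt; then 100 °C
Reagents that add atoms: none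
Why: Proposed new method: Et3N dehydrochlorinates 16 to ketene 22, the nucleophilic CH carbon of siloxyalkyne 21 adds to the ketene carbonyl carbon and the [2+2] adduct closes to the 3-siloxycyclobutenone 23; on heating, 23 opens by reversible conrotatory 4π electrocyclic ring opening to dienylketene 24, which closes by disrotatory 6π electrocyclization onto pyranone C3 to dienone 25, and enolization gives phenol 26. The closest known reaction type is the benzannulation of aryl and vinyl ketenes with heterosubstituted alkynes (Smith–Hoehn and Danheiser benzannulations); a 2-pyranon-4-yl ketene has not been used, but its C3=C4 bond is an enoate alkene placed exactly as the vinyl group of a vinylketene. The only ring that persists, the benzo ring, is closed by the 6π electrocyclization that forms C8–C8a after the cycloaddition has formed C5–C6 and C7–C8; the four-membered ring of 23 is transient. No stereocentre is set, because the quaternary carbon of 23 and C8a of 25 both end as aromatic carbons. The step needs the right orientation of the [2+2] addition, which the polarization of the ynol ether secures so that the ketene oxygen emerges as the free chelated 8-OH and the alkyne oxygen as the 6-silyl ether, and it needs ring closure at C3 and not at C5 of the pyranone, which bond localization secures, since only C3=C4 is a double bond in conjugation with the dienylketene and closure at C5 would give a non-benzenoid 2-benzopyran-3-one.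

Step 13
Reactants: 26 5-{[4-(benzyloxy)-2-methoxy-6-(methoxymethyl)phenyl]methyl}-8-hydroxy-3-methyl-6-(triisopropylsilyloxy)-1H-isochromen-1-one
Product: 27 5-{[4-(benzyloxy)-2-methoxy-6-(methoxymethyl)phenyl]methyl}-8-methoxy-3-methyl-6-(triisopropylsilyloxy)-1H-isochromen-1-one
Conditions: MeI, Ag2O, MeCN, 40 °C, dark
Reagents that add atoms: methyl iodide, CI
Why: O-Methylation of the chelated peri-hydroxyl with methyl iodide and silver oxide works without a soluble base, so the aryl silyl ether para to the lactone-bearing carbon should survive and the two oxygens stay differentiated.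

Step 14
Reactants: 27 5-{[4-(benzyloxy)-2-methoxy-6-(methoxymethyl)phenyl]methyl}-8-methoxy-3-methyl-6-(triisopropylsilyloxy)-1H-isochromen-1-one
Product: 28 5-{[4-(benzyloxy)-2-methoxy-6-(methoxymethyl)phenyl]methyl}-6-hydroxy-8-methoxy-3-methyl-1H-isochromen-1-one
Conditions: Bu4NF, AcOH, THF, 0 °C
Reagents that add atoms: none
Why: Fluoride-induced cleavage of the aryl silyl ether, buffered with acetic acid, should free the 6-hydroxyl without opening the lactone.

Step 15
Reactants: 28 5-{[4-(benzyloxy)-2-methoxy-6-(methoxymethyl)phenyl]methyl}-6-hydroxy-8-methoxy-3-methyl-1H-isochromen-1-one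
Product: 29 6-hydroxy-5-{[4-hydroxy-2-methoxy-6-(methoxymethyl)phenyl]methyl}-8-methoxy-3-methyl-1H-isochromen-1-one (CNP0481202.0)
Conditions: H2 (1 atm), 10% Pd/C, EtOAc, rt
Reagents that add atoms: none
Why: Hydrogenolysis of an aryl benzyl ether over palladium in an aprotic solvent is much faster than cleavage of the ortho-substituted benzylic methyl ether or reduction of the enol-lactone double bond.

**Compound list**

1 | 3,5-bis(benzyloxy)benzyl alcohol | OCc1cc(OCc2ccccc2)cc(OCc2ccccc2)c1 | starting material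
2 | 1,3-bis(benzyloxy)-5-(methoxymethyl)benzene | COCc1cc(OCc2ccccc2)cc(OCc2ccccc2)c1 | intermediate
3 | N-{[2,4-bis(benzyloxy)-6-(methoxymethyl)phenyl]methylidene}-N-methylmethanaminium chloride | COCc1cc(OCc2ccccc2)cc(OCc2ccccc2)c1C=[N+](C)C.[Cl-] | intermediate
4 | 2,4-bis(benzyloxy)-6-(methoxymethyl)benzaldehyde | COCc1cc(OCc2ccccc2)cc(OCc2ccccc2)c1C=O | intermediate
5 | 4-(benzyloxy)-2-hydroxy-6-(methoxymethyl)benzaldehyde | COCc1cc(OCc2ccccc2)cc(O)c1C=O | intermediate
6 | 4-(benzyloxy)-2-methoxy-6-(methoxymethyl)benzaldehyde | COCc1cc(OCc2ccccc2)cc(OC)c1C=O | intermediate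
7 | tert-butyl 2-(diethoxyphosphoryl)acetate | CCOP(=O)(CC(=O)OC(C)(C)C)OCC | starting material
8 | tert-butyl (E)-3-[4-(benzyloxy)-2-methoxy-6-(methoxymethyl)phenyl]prop-2-enoate | COCc1cc(OCc2ccccc2)cc(OC)c1/C=C/C(=O)OC(C)(C)C | intermediate
9 | tert-butyl 3-[4-(benzyloxy)-2-methoxy-6-(methoxymethyl)phenyl]propanoate | COCc1cc(OCc2ccccc2)cc(OC)c1CCC(=O)OC(C)(C)C | intermediate
10 | 4-hydroxy-6-methyl-2H-pyran-2-one (triacetic acid lactone) | Cc1cc(O)cc(=O)o1 | starting material
11 | 4-bromo-6-methyl-2H-pyran-2-one | Cc1cc(Br)cc(=O)o1 | intermediate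
12 | lithium enolate of 9 | COCc1cc(OCc2ccccc2)cc(OC)c1CC=C(O[Li])OC(C)(C)C | intermediate
13 | chlorozinc enolate of 9 (carbon-bound form) | COCc1cc(OCc2ccccc2)cc(OC)c1CC([Zn]Cl)C(=O)OC(C)(C)C | intermediate
14 | tert-butyl 3-[4-(benzyloxy)-2-methoxy-6-(methoxymethyl)phenyl]-2-(6-methyl-2-oxo-2H-pyran-4-yl)propanoate, racemic | Cc1cc(C(Cc2c(COC)cc(OCc3ccccc3)cc2OC)C(=O)OC(C)(C)C)cc(=O)o1 | intermediate
15 | 3-[4-(benzyloxy)-2-methoxy-6-(methoxymethyl)phenyl]-2-(6-methyl-2-oxo-2H-pyran-4-yl)propanoic acid, racemic | Cc1cc(C(Cc2c(COC)cc(OCc3ccccc3)cc2OC)C(=O)O)cc(=O)o1 | intermediate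
16 | 3-[4-(benzyloxy)-2-methoxy-6-(methoxymethyl)phenyl]-2-(6-methyl-2-oxo-2H-pyran-4-yl)propanoyl chloride, racemic | Cc1cc(C(Cc2c(COC)cc(OCc3ccccc3)cc2OC)C(=O)Cl)cc(=O)o1 | intermediate
17 | acetylene | C#C | starting material
18 | triisopropylsilyl trifluoromethanesulfonate | CC(C)[Si](OS(=O)(=O)C(F)(F)F)(C(C)C)C(C)C | starting material
19 | lithium acetylide | [Li]C#C | intermediate
20 | lithium ethynolate | [Li]OC#C | intermediate
21 | (triisopropylsilyloxy)ethyne | CC(C)[Si](OC#C)(C(C)C)C(C)C | intermediate
22 | 2-{[4-(benzyloxy)-2-methoxy-6-(methoxymethyl)phenyl]methyl}-2-(6-methyl-2-oxo-2H-pyran-4-yl)ethen-1-one (ketene) | Cc1cc(C(Cc2c(COC)cc(OCc3ccccc3)cc2OC)=C=O)cc(=O)o1 | intermediate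
23 | 4-{[4-(benzyloxy)-2-methoxy-6-(methoxymethyl)phenyl]methyl}-4-(6-methyl-2-oxo-2H-pyran-4-yl)-3-(triisopropylsilyloxy)cyclobut-2-en-1-one, racemic | Cc1cc(C2(Cc3c(COC)cc(OCc4ccccc4)cc3OC)C(=O)C=C2O[Si](C(C)C)(C(C)C)C(C)C)cc(=O)o1 | intermediate
24 | 5-[4-(benzyloxy)-2-methoxy-6-(methoxymethyl)phenyl]-4-(6-methyl-2-oxo-2H-pyran-4-yl)-3-(triisopropylsilyloxy)penta-1,3-dien-1-one, pyranonyl group cis to the ketenyl group | O=C=C/C(O[Si](C(C)C)(C(C)C)C(C)C)=C(\c1cc(C)oc(=O)c1)Cc1c(COC)cc(OCc2ccccc2)cc1OC | intermediate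
25 | 5-{[4-(benzyloxy)-2-methoxy-6-(methoxymethyl)phenyl]methyl}-3-methyl-6-(triisopropylsilyloxy)-8aH-isochromene-1,8-dione, racemic | O=C1C=C(O[Si](C(C)C)(C(C)C)C(C)C)C(Cc2c(COC)cc(OCc3ccccc3)cc2OC)=C2C=C(C)OC(=O)C12 | intermediate
26 | 5-{[4-(benzyloxy)-2-methoxy-6-(methoxymethyl)phenyl]methyl}-8-hydroxy-3-methyl-6-(triisopropylsilyloxy)-1H-isochromen-1-one | COCc1cc(OCc2ccccc2)cc(OC)c1Cc1c(O[Si](C(C)C)(C(C)C)C(C)C)cc(O)c2c(=O)oc(C)cc12 | intermediate
27 | 5-{[4-(benzyloxy)-2-methoxy-6-(methoxymethyl)phenyl]methyl}-8-methoxy-3-methyl-6-(triisopropylsilyloxy)-1H-isochromen-1-one | COCc1cc(OCc2ccccc2)cc(OC)c1Cc1c(O[Si](C(C)C)(C(C)C)C(C)C)cc(OC)c2c(=O)oc(C)cc12 | intermediate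
28 | 5-{[4-(benzyloxy)-2-methoxy-6-(methoxymethyl)phenyl]methyl}-6-hydroxy-8-methoxy-3-methyl-1H-isochromen-1-one | COCc1cc(OCc2ccccc2)cc(OC)c1Cc1c(O)cc(OC)c2c(=O)oc(C)cc12 | intermediate
29 | 6-hydroxy-5-{[4-hydroxy-2-methoxy-6-(methoxymethyl)phenyl]methyl}-8-methoxy-3-methyl-1H-isochromen-1-one (CNP0481202.0) | COCc1cc(O)cc(OC)c1Cc1c(O)cc(OC)c2c(=O)oc(C)cc12 | target

**Step count**

Total: 15 steps. Longest linear sequence: 13 steps (steps 1–6, 8–10, 12–15).

**Steps most likely to fail**

1. Step 12 (the step that carries the new-method label). The ketene may dimerize or be consumed before the cycloaddition. The dienylketene may also fail to close onto the electron-poor pyranone C3=C4 bond, reverting to the cyclobutenone or undergoing a 1,5-hydrogen shift from the benzylic methylene.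
Fallback (known chemistry only): the C5–CH2 bond is made by Negishi coupling on a preformed benzo ring. The sequence sets out from aldehyde 6 and comes back to the route at target 29.
Commercial methyl 2,4-dihydroxy-6-methylbenzoate (COC(=O)c1c(C)cc(O)cc1O) is benzylated at the non-chelated 4-hydroxyl (BnBr, K2CO3, acetone) to methyl 4-(benzyloxy)-2-hydroxy-6-methylbenzoate F1. Methylation (MeI, K2CO3, DMF) gives methyl 4-(benzyloxy)-2-methoxy-6-methylbenzoate F2, and bromination para to the methoxy group (NBS, MeCN) gives methyl 4-(benzyloxy)-3-bromo-6-methoxy-2-methylbenzoate F3.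
Lateral lithiation of the toluate methyl group (LiN(i-Pr)2, THF, –78 °C) and acylation with N-methoxy-N-methylacetamide should give methyl 4-(benzyloxy)-3-bromo-6-methoxy-2-(2-oxopropyl)benzoate F4. Enol lactonization (TsOH, toluene, reflux) then gives 6-(benzyloxy)-5-bromo-8-methoxy-3-methyl-1H-isochromen-1-one F5.
Aldehyde 6 is reduced (NaBH4, MeOH) to [4-(benzyloxy)-2-methoxy-6-(methoxymethyl)phenyl]methanol F6 and converted (SOCl2, CH2Cl2, 0 °C) into 5-(benzyloxy)-2-(chloromethyl)-1-methoxy-3-(methoxymethyl)benzene F7. Without storage, zinc insertion (Zn dust, LiCl, THF) gives {[4-(benzyloxy)-2-methoxy-6-(methoxymethyl)phenyl]methyl}zinc chloride F8.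
Negishi coupling of F5 with F8 (Pd(OAc)2, SPhos, THF, rt to 50 °C) should give 6-(benzyloxy)-5-{[4-(benzyloxy)-2-methoxy-6-(methoxymethyl)phenyl]methyl}-8-methoxy-3-methyl-1H-isochromen-1-one F9. Hydrogenolysis of both benzyl ethers (H2, Pd/C, EtOAc) gives 29.

2. Step 8. Transmetalation of the α-branched zinc enolate may be slow, so that β-hydride elimination from the palladium enolate or attack of the enolate on the pyranone ring takes over.
Fallback: the coupling is done with the unbranched enolate and the benzyl arm is added afterwards by condensation. The sequence sets out from bromopyranone 11 and aldehyde 6 and comes back at ester 14.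
Coupling of 11 with the Reformatsky reagent from tert-butyl bromoacetate and zinc (Pd(dba)2, P(t-Bu)3, THF, rt) should give tert-butyl 2-(6-methyl-2-oxo-2H-pyran-4-yl)acetate F10. Knoevenagel condensation of F10 with 6 (TiCl4, pyridine, THF, 0 °C to rt) gives tert-butyl 3-[4-(benzyloxy)-2-methoxy-6-(methoxymethyl)phenyl]-2-(6-methyl-2-oxo-2H-pyran-4-yl)prop-2-enoate F11, as either alkene isomer. Conjugate reduction of the doubly activated alkene (NaBH4, MeOH–THF, 0 °C) gives 14.

3. Step 11. Monolithium acetylide may disproportionate to the insoluble dilithium salt before oxygen transfer, the ynolate may be silylated at carbon, and the volatile product may be lost on isolation.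
Fallback: the classical two-stage elimination route to ynol ethers, setting out from silyl triflate 18 and coming back at alkyne 21.
The lithium enolate of acetaldehyde (from THF and n-BuLi by cycloreversion) is silylated on oxygen with 18 to give triisopropyl(vinyloxy)silane F12. Bromine addition (Br2, CH2Cl2, –78 °C) gives (1,2-dibromoethoxy)triisopropylsilane F13, and dehydrobromination with Et3N gives mainly [(Z)-2-bromoethenyloxy]triisopropylsilane F14. A second, anti dehydrobromination (LiN(i-Pr)2, THF, –78 °C, then methanol quench) gives 21.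

**Further compounds**

F1 | step 12 | methyl 4-(benzyloxy)-2-hydroxy-6-methylbenzoate | COC(=O)c1c(C)cc(OCc2ccccc2)cc1O
F2 | step 12 | methyl 4-(benzyloxy)-2-methoxy-6-methylbenzoate | COC(=O)c1c(C)cc(OCc2ccccc2)cc1OC
F3 | step 12 | methyl 4-(benzyloxy)-3-bromo-6-methoxy-2-methylbenzoate | COC(=O)c1c(C)c(Br)c(OCc2ccccc2)cc1OC
F4 | step 12 | methyl 4-(benzyloxy)-3-bromo-6-methoxy-2-(2-oxopropyl)benzoate | COC(=O)c1c(CC(C)=O)c(Br)c(OCc2ccccc2)cc1OC
F5 | step 12 | 6-(benzyloxy)-5-bromo-8-methoxy-3-methyl-1H-isochromen-1-one | Cc1cc2c(Br)c(OCc3ccccc3)cc(OC)c2c(=O)o1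
F6 | step 12 | [4-(benzyloxy)-2-methoxy-6-(methoxymethyl)phenyl]methanol | COCc1cc(OCc2ccccc2)cc(OC)c1CO
F7 | step 12 | 5-(benzyloxy)-2-(chloromethyl)-1-methoxy-3-(methoxymethyl)benzene | COCc1cc(OCc2ccccc2)cc(OC)c1CCl
F8 | step 12 | {[4-(benzyloxy)-2-methoxy-6-(methoxymethyl)phenyl]methyl}zinc chloride | COCc1cc(OCc2ccccc2)cc(OC)c1C[Zn]Cl
F9 | step 12 | 6-(benzyloxy)-5-{[4-(benzyloxy)-2-methoxy-6-(methoxymethyl)phenyl]methyl}-8-methoxy-3-methyl-1H-isochromen-1-one | COCc1cc(OCc2ccccc2)cc(OC)c1Cc1c(OCc2ccccc2)cc(OC)c2c(=O)oc(C)cc12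
F10 | step 8 | tert-butyl 2-(6-methyl-2-oxo-2H-pyran-4-yl)acetate | Cc1cc(CC(=O)OC(C)(C)C)cc(=O)o1
F11 | step 8 | tert-butyl 3-[4-(benzyloxy)-2-methoxy-6-(methoxymethyl)phenyl]-2-(6-methyl-2-oxo-2H-pyran-4-yl)prop-2-enoate, alkene geometry not fixed | COCc1cc(OCc2ccccc2)cc(OC)c1C=C(C(=O)OC(C)(C)C)c1cc(C)oc(=O)c1
F12 | step 11 | triisopropyl(vinyloxy)silane | C=CO[Si](C(C)C)(C(C)C)C(C)C
F13 | step 11 | (1,2-dibromoethoxy)triisopropylsilane, racemic | BrCC(Br)O[Si](C(C)C)(C(C)C)C(C)C
F14 | step 11 | [(Z)-2-bromoethenyloxy]triisopropylsilane | Br/C=C\O[Si](C(C)C)(C(C)C)C(C)C
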